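**Assumption:** the name is taken only as a label; the SMILES is read as the C2-symmetric (2S,3S,4S,5S)-2,5-bis(4-hydroxy-3-methoxyphenyl)-3,4-bis(hydroxymethyl)oxolane, with 2,3-cis, 3,4-trans and 4,5-cis substituents.

**Abbreviations:** ArT = 3-methoxy-4-(triisopropylsilyloxy)phenyl; TIPS = triisopropylsilyl; TBDPS = tert-butyldiphenylsilyl; TBS = tert-butyldimethylsilyl; TMS = trimethylsilyl. Oxolane numbering: O1, C2 (aryl introduced last), C3, C4, C5 (aryl from the aldol).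

## Retrosynthetic overview

1. Target ⇐ fluoride removal of four silyl groups from a fully silylated 2,5-diaryl-3,4-bis(oxymethyl)oxolane.
2. C2–aryl bond ⇐ arylzinc addition to the oxocarbenium ion of a 2-benzenesulfonyl oxolane; attack anti to the C4 and C5 groups gives the 2,3-cis, 2,5-trans array.
3. C3–CH2OH ⇐ trans-selective aldol of the γ-aryl butyrolactone enolate with formaldehyde.
4. The only ring, the oxolane, is closed early as a lactol (then lactone) by oxidative cleavage of an allyl group onto the benzylic hydroxyl.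
5. C4–C5 bond and both of its stereocentres ⇐ auxiliary-controlled intermolecular anti-aldol of an N-pent-4-enoyl oxazolidinone with O-silylated vanillin, which is the key fragment union.

## Route

Step 1
Reactants: 1 vanillin
Product: 2 3-methoxy-4-(triisopropylsilyloxy)benzaldehyde
Conditions: TIPSCl, imidazole, DMF, rt
Reagents that add atoms: chlorotriisopropylsilane, CC(C)[Si](Cl)(C(C)C)C(C)C
Why: Phenol silylation gives an aryl silyl ether that survives base, hydride, oxidants and organometallics and is removed by fluoride at the end.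

Step 2
Reactants: 3 (S)-4-benzyl-1,3-oxazolidin-2-one; 4 pent-4-enoyl chloride
Product: 6 (S)-4-benzyl-3-(pent-4-enoyl)-1,3-oxazolidin-2-one, via lithium oxazolidinide 5 (not isolated)
Conditions: n-BuLi, THF, −78 °C; then 4, −78 → 0 °C
Reagents that add atoms: none
Why: N-acylation of the lithiated Evans auxiliary with an acid chloride is quantitative and creates no new stereocentre.

Step 3
Reactants: 6 (S)-4-benzyl-3-(pent-4-enoyl)-1,3-oxazolidin-2-one; 2 3-methoxy-4-(triisopropylsilyloxy)benzaldehyde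
Product: 8 (4S)-4-benzyl-3-{(2R)-2-[(S)-hydroxy(ArT)methyl]pent-4-enoyl}-1,3-oxazolidin-2-one, via trimethylsilyl ether 7 (not isolated)
Conditions: MgCl2 (0.2 equiv), NaSbF6 (0.3 equiv), Et3N, TMSCl, EtOAc, rt; then citric acid, MeOH, rt
Reagents that add atoms: none
Why: Evans magnesium-halide-catalysed direct anti-aldol addition, in which the chelated Z-enolate reacts through a boat-like transition state on the face away from the benzyl group and silylation of the aldolate makes it irreversible, sets C4 (2R in the adduct) and C5 (S) in the anti relationship that becomes 4,5-cis in the ring.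

Step 4
Reactants: 8 anti-aldol adduct
Product: 9 (1S,2S)-1-ArT-2-(prop-2-en-1-yl)propane-1,3-diol
Conditions: LiBH4, MeOH (1 equiv), THF, 0 °C
Reagents that add atoms: none
Why: Reductive cleavage of the imide by hydride releases the primary alcohol and the recoverable auxiliary without touching either stereocentre.

Step 5
Reactants: 9 diol
Product: 10 (1S,2S)-2-(TBDPS-oxymethyl)-1-ArT-pent-4-en-1-ol
Conditions: TBDPSCl, imidazole, CH2Cl2, 0 °C
Reagents that add atoms: tert-butylchlorodiphenylsilane, CC(C)(C)[Si](Cl)(c1ccccc1)c1ccccc1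
Why: Selective silylation of the primary over the hindered secondary benzylic hydroxyl with a bulky silyl chloride leaves the C5 hydroxyl free for ring closure.

Step 6
Reactants: 10 mono-silyl ether
Product: 13 (4S,5S)-4-(TBDPS-oxymethyl)-5-ArT-oxolan-2-ol (anomer mixture), via triol 11 (not isolated), via hydroxy aldehyde 12 (not isolated)
Conditions: OsO4 (2 mol%), NaIO4, 2,6-lutidine, dioxane/H2O (3:1), rt
Reagents that add atoms: sodium periodate, [Na+].[O-]I(=O)(=O)=O; osmium tetroxide, O=[Os](=O)(=O)=O (it hands the new oxygen to the alkene and is regenerated by NaIO4)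
Why: Lemieux–Johnson oxidative cleavage of the terminal alkene gives the aldehyde, which the benzylic hydroxyl traps at once as the five-membered lactol, so the oxolane ring forms with C4 and C5 unchanged.

Step 7
Reactants: 13 lactol
Product: 14 (4S,5S)-4-(TBDPS-oxymethyl)-5-ArT-oxolan-2-one
Conditions: TEMPO (10 mol%), PhI(OAc)2, CH2Cl2, rt
Reagents that add atoms: none
Why: Oxoammonium (TEMPO) oxidation of a lactol to the lactone is mild and neutral and spares the silyl ethers and the benzylic C–O bond.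

Step 8
Reactants: 14 lactone
Product: 16 (3S,4S,5S)-3-(hydroxymethyl)-4-(TBDPS-oxymethyl)-5-ArT-oxolan-2-one, via lithium enolate 15 (not isolated)
Conditions: LiN(i-Pr)2, THF, −78 °C; HCHO (gas, from cracking paraformaldehyde), −78 → −30 °C; AcOH
Reagents that add atoms: formaldehyde, C=O
Why: Aldol addition of the lactone lithium enolate to monomeric formaldehyde occurs on the face opposite the cis C4 and C5 substituents, which sets C3 trans to C4.

Step 9
Reactants: 16 hydroxymethyl lactone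
Product: 17 (3S,4S,5S)-3-(TBS-oxymethyl)-4-(TBDPS-oxymethyl)-5-ArT-oxolan-2-one
Conditions: TBSCl, imidazole, DMF, rt
Reagents that add atoms: tert-butylchlorodimethylsilane, CC(C)(C)[Si](C)(C)Cl
Why: Silylation of the primary alcohol blocks retro-aldol and dehydration and keeps every protecting group fluoride-labile.

Step 10
Reactants: 17 lactone
Product: 18 (3S,4S,5S)-3-(TBS-oxymethyl)-4-(TBDPS-oxymethyl)-5-ArT-oxolan-2-ol (anomer mixture)
Conditions: i-Bu2AlH, CH2Cl2, −78 °C; aq. potassium sodium tartrate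
Reagents that add atoms: none
Why: Partial hydride reduction of a γ-lactone stops at the lactol at low temperature because the tetrahedral aluminium alkoxide is stable until work-up.

Step 11
Reactants: 18 lactol
Product: 19 (3S,4S,5S)-2-(benzenesulfonyl)-3-(TBS-oxymethyl)-4-(TBDPS-oxymethyl)-5-ArT-oxolane (anomer mixture)
Conditions: PhSO2H, CaCl2, CH2Cl2, rt
Reagents that add atoms: benzenesulfinic acid, O=S(O)c1ccccc1
Why: Ley anomeric sulfone formation (acid-promoted exchange of the lactol hydroxyl for sulfinate with CaCl2 taking up water) gives a bench-stable oxocarbenium precursor under conditions too mild to ionise the C5 benzylic ether.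

Step 12
Reactants: 20 4-bromo-2-methoxyphenol
Product: 21 (4-bromo-2-methoxyphenoxy)triisopropylsilane
Conditions: TIPSCl, imidazole, DMF, rt
Reagents that add atoms: chlorotriisopropylsilane, CC(C)[Si](Cl)(C(C)C)C(C)C
Why: Phenol silylation gives the same aryl protecting group as in the first half so that one fluoride step finishes the synthesis.

Step 13
Reactants: 19 anomeric sulfone; 21 (4-bromo-2-methoxyphenoxy)triisopropylsilane
Product: 24 (2S,3S,4S,5S)-2,5-bis(ArT)-3-(TBS-oxymethyl)-4-(TBDPS-oxymethyl)oxolane, via arylmagnesium bromide 22 (not isolated), via arylzinc bromide 23 (not isolated)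
Conditions: 21, Mg, THF, reflux; ZnBr2, THF, 0 °C; then 19, THF, rt
Reagents that add atoms: none
Why: Ley-type sulfone displacement, in which zinc ionises the sulfone to the oxocarbenium ion and the arylzinc adds by inside attack on the envelope with the C3 and C4 side chains pseudo-equatorial (anti to the C4 CH2OSi group and the C5 aryl), sets C2 (S) as 2,3-cis and 2,5-trans.

Step 14
Reactants: 24 tetrasilyl ether
Product: 25 (2S,3S,4S,5S)-2,5-bis(4-hydroxy-3-methoxyphenyl)-3,4-bis(hydroxymethyl)oxolane (target)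
Conditions: Bu4NF, AcOH, THF, 0 °C → rt
Reagents that add atoms: none
Why: Buffered fluoride desilylation removes the two aryl and two alkyl silyl ethers under non-acidic, non-reductive conditions, so the acid-sensitive cis benzylic ether centres are not epimerised or hydrogenolysed.

## Compound list

1 | vanillin (4-hydroxy-3-methoxybenzaldehyde) | COc1cc(C=O)ccc1O | starting material
2 | 3-methoxy-4-(triisopropylsilyloxy)benzaldehyde | COc1cc(C=O)ccc1O[Si](C(C)C)(C(C)C)C(C)C | intermediate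
3 | (S)-4-benzyl-1,3-oxazolidin-2-one | O=C1N[C@@H](Cc2ccccc2)CO1 | starting material
4 | pent-4-enoyl chloride | C=CCCC(=O)Cl | starting material
5 | lithium salt of 3 (N-lithio-(S)-4-benzyl-1,3-oxazolidin-2-one) | [Li]N1[C@@H](Cc2ccccc2)COC1=O | intermediate
6 | (S)-4-benzyl-3-(pent-4-enoyl)-1,3-oxazolidin-2-one | C=CCCC(=O)N1[C@@H](Cc2ccccc2)COC1=O | intermediate
7 | (4S)-4-benzyl-3-{(2R)-2-[(S)-(ArT)(trimethylsilyloxy)methyl]pent-4-enoyl}-1,3-oxazolidin-2-one | C=CC[C@H]([C@H](O[Si](C)(C)C)c1ccc(O[Si](C(C)C)(C(C)C)C(C)C)c(OC)c1)C(=O)N1[C@@H](Cc2ccccc2)COC1=O | intermediate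
8 | (4S)-4-benzyl-3-{(2R)-2-[(S)-hydroxy(ArT)methyl]pent-4-enoyl}-1,3-oxazolidin-2-one (anti-aldol adduct) | C=CC[C@H]([C@H](O)c1ccc(O[Si](C(C)C)(C(C)C)C(C)C)c(OC)c1)C(=O)N1[C@@H](Cc2ccccc2)COC1=O | intermediate
9 | (1S,2S)-1-ArT-2-(prop-2-en-1-yl)propane-1,3-diol | C=CC[C@H]([C@H](O)c1ccc(O[Si](C(C)C)(C(C)C)C(C)C)c(OC)c1)CO | intermediate
10 | (1S,2S)-2-(TBDPS-oxymethyl)-1-ArT-pent-4-en-1-ol | C=CC[C@H]([C@H](O)c1ccc(O[Si](C(C)C)(C(C)C)C(C)C)c(OC)c1)CO[Si](c1ccccc1)(c1ccccc1)C(C)(C)C | intermediate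
11 | (4S,5S)-4-(TBDPS-oxymethyl)-5-ArT-pentane-1,2,5-triol (both C2 epimers) | OCC(O)C[C@H]([C@H](O)c1ccc(O[Si](C(C)C)(C(C)C)C(C)C)c(OC)c1)CO[Si](c1ccccc1)(c1ccccc1)C(C)(C)C | intermediate
12 | (3S,4S)-3-(TBDPS-oxymethyl)-4-hydroxy-4-ArT-butanal | O=CC[C@H]([C@H](O)c1ccc(O[Si](C(C)C)(C(C)C)C(C)C)c(OC)c1)CO[Si](c1ccccc1)(c1ccccc1)C(C)(C)C | intermediate
13 | (4S,5S)-4-(TBDPS-oxymethyl)-5-ArT-oxolan-2-ol (anomer mixture; 4,5-cis) | OC1C[C@@H](CO[Si](c2ccccc2)(c2ccccc2)C(C)(C)C)[C@@H](c2ccc(O[Si](C(C)C)(C(C)C)C(C)C)c(OC)c2)O1 | intermediate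
14 | (4S,5S)-4-(TBDPS-oxymethyl)-5-ArT-oxolan-2-one (4,5-cis lactone) | O=C1C[C@@H](CO[Si](c2ccccc2)(c2ccccc2)C(C)(C)C)[C@@H](c2ccc(O[Si](C(C)C)(C(C)C)C(C)C)c(OC)c2)O1 | intermediate
15 | lithium enolate of 14 ((4S,5S)-2-lithiooxy-4-(TBDPS-oxymethyl)-5-ArT-4,5-dihydrofuran) | [Li]OC1=C[C@@H](CO[Si](c2ccccc2)(c2ccccc2)C(C)(C)C)[C@@H](c2ccc(O[Si](C(C)C)(C(C)C)C(C)C)c(OC)c2)O1 | intermediate
16 | (3S,4S,5S)-3-(hydroxymethyl)-4-(TBDPS-oxymethyl)-5-ArT-oxolan-2-one (3,4-trans, 4,5-cis) | O=C1[C@H](CO)[C@@H](CO[Si](c2ccccc2)(c2ccccc2)C(C)(C)C)[C@@H](c2ccc(O[Si](C(C)C)(C(C)C)C(C)C)c(OC)c2)O1 | intermediate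
17 | (3S,4S,5S)-3-(TBS-oxymethyl)-4-(TBDPS-oxymethyl)-5-ArT-oxolan-2-one | O=C1[C@H](CO[Si](C)(C)C(C)(C)C)[C@@H](CO[Si](c2ccccc2)(c2ccccc2)C(C)(C)C)[C@@H](c2ccc(O[Si](C(C)C)(C(C)C)C(C)C)c(OC)c2)O1 | intermediate
18 | (3S,4S,5S)-3-(TBS-oxymethyl)-4-(TBDPS-oxymethyl)-5-ArT-oxolan-2-ol (anomer mixture) | OC1[C@H](CO[Si](C)(C)C(C)(C)C)[C@@H](CO[Si](c2ccccc2)(c2ccccc2)C(C)(C)C)[C@@H](c2ccc(O[Si](C(C)C)(C(C)C)C(C)C)c(OC)c2)O1 | intermediate
19 | (3S,4S,5S)-2-(benzenesulfonyl)-3-(TBS-oxymethyl)-4-(TBDPS-oxymethyl)-5-ArT-oxolane (anomer mixture) | O=S(=O)(c1ccccc1)C1[C@H](CO[Si](C)(C)C(C)(C)C)[C@@H](CO[Si](c2ccccc2)(c2ccccc2)C(C)(C)C)[C@@H](c2ccc(O[Si](C(C)C)(C(C)C)C(C)C)c(OC)c2)O1 | intermediate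
20 | 4-bromo-2-methoxyphenol | COc1cc(Br)ccc1O | starting material
21 | (4-bromo-2-methoxyphenoxy)triisopropylsilane | COc1cc(Br)ccc1O[Si](C(C)C)(C(C)C)C(C)C | intermediate
22 | [3-methoxy-4-(triisopropylsilyloxy)phenyl]magnesium bromide | COc1cc([Mg]Br)ccc1O[Si](C(C)C)(C(C)C)C(C)C | intermediate
23 | [3-methoxy-4-(triisopropylsilyloxy)phenyl]zinc bromide | COc1cc([Zn]Br)ccc1O[Si](C(C)C)(C(C)C)C(C)C | intermediate
24 | (2S,3S,4S,5S)-2,5-bis(ArT)-3-(TBS-oxymethyl)-4-(TBDPS-oxymethyl)oxolane (2,3-cis, 3,4-trans, 4,5-cis) | COc1cc([C@H]2O[C@H](c3ccc(O[Si](C(C)C)(C(C)C)C(C)C)c(OC)c3)[C@H](CO[Si](c3ccccc3)(c3ccccc3)C(C)(C)C)[C@H]2CO[Si](C)(C)C(C)(C)C)ccc1O[Si](C(C)C)(C(C)C)C(C)C | intermediate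
25 | (2S,3S,4S,5S)-2,5-bis(4-hydroxy-3-methoxyphenyl)-3,4-bis(hydroxymethyl)oxolane | COc1cc([C@H]2O[C@H](c3ccc(O)c(OC)c3)[C@H](CO)[C@H]2CO)ccc1O | target

## Step count and risks

Total step count: 14. Longest linear sequence: 12 (steps 1, 3 to 11, 13 and 14, from vanillin).

**Risk 1 – step 3 (anti-aldol).** The electron-rich aldehyde and the α-allyl imide may give low conversion or a poor anti:syn ratio.
The fallback sets out from 2 and comes back at 9, making the anti relationship by chelate-controlled alkylation instead of by an aldol transition state. Aldehyde 2 is added to the lithium enolate of ethyl acetate (LiN(i-Pr)2, EtOAc, THF, −78 °C) to give racemic ethyl 3-hydroxy-3-ArT-propanoate F1. Dess–Martin periodinane oxidises it to the β-keto ester ethyl 3-oxo-3-ArT-propanoate F2. Asymmetric transfer hydrogenation (RuCl(p-cymene)[(S,S)-TsDPEN], HCO2H/Et3N) gives ethyl (3S)-3-hydroxy-3-ArT-propanoate F3. Fráter–Seebach allylation of its dianion (LiN(i-Pr)2 2.2 equiv, allyl bromide, THF/DMPU, −78 → −20 °C) gives the anti product ethyl (2R)-2-[(S)-hydroxy(ArT)methyl]pent-4-enoate F4. LiAlH4 (THF, 0 °C) reduces the ester to diol 9.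

**Risk 2 – step 8 (formaldehyde aldol).** Monomeric formaldehyde is awkward to dose, and over-addition or dehydration to the α-methylene lactone can lower the yield.
The fallback sets out from 14 and comes back at 16, bringing in the carbon as CO2 at the acid oxidation level. Enolate 15 is quenched with dry CO2 at −78 °C to give the trans acid (3S,4S,5S)-4-(TBDPS-oxymethyl)-5-ArT-2-oxooxolane-3-carboxylic acid F5. BH3·SMe2 (THF, 0 °C) then reduces the free carboxylic acid chemoselectively in the presence of the lactone to give 16.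

**Risk 3 – step 13 (arylzinc addition).** The facial selectivity at C2 may be eroded by the bulky silyloxymethyl groups, giving the 2,3-trans epimer.
The fallback sets out from 17 (with the aryl part from 20) and comes back at 25. It sets C2 on an open chain by reagent control and closes the ring by SN2 with inversion, using a sulfonate-deactivated aryl ring so that the benzylic leaving group does not ionise.
- Lactone 17 is opened with MeNH(OMe)·HCl/AlMe3 (CH2Cl2, 0 °C) to the hydroxy Weinreb amide (2S,3S,4S)-2-(TBS-oxymethyl)-3-(TBDPS-oxymethyl)-4-hydroxy-N-methoxy-N-methyl-4-ArT-butanamide F6.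
- The benzylic hydroxyl is capped at once (Et3SiCl, imidazole, DMF) to give the 4-O-triethylsilyl ether of that amide F7.
- Phenol 20 is tosylated (TsCl, Et3N, CH2Cl2) to 4-bromo-2-methoxyphenyl 4-methylbenzenesulfonate F8.
- Bromine–magnesium exchange (i-PrMgCl·LiCl, THF, −15 °C) gives [3-methoxy-4-(tosyloxy)phenyl]magnesium chloride F9, which adds to F7 to give the aryl ketone (2S,3S,4S)-1-[3-methoxy-4-(tosyloxy)phenyl]-2-(TBS-oxymethyl)-3-(TBDPS-oxymethyl)-4-(triethylsilyloxy)-4-ArT-butan-1-one F10.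
- Reduction with the appropriate enantiomer of 2-methyl-CBS-oxazaborolidine and BH3·SMe2 (aryl as the large group) gives the (1R)-configured alcohol (1R,2S,3S,4S)-1-[3-methoxy-4-(tosyloxy)phenyl]-2-(TBS-oxymethyl)-3-(TBDPS-oxymethyl)-4-(triethylsilyloxy)-4-ArT-butan-1-ol F11.
- MsCl/Et3N (CH2Cl2, −20 °C) converts it into the 1-O-methanesulfonate of that alcohol F12.
- HF·pyridine/pyridine (THF, 0 °C) removes only the triethylsilyl group to give the 4-hydroxy 1-methanesulfonate F13.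
- NaH (THF, 0 °C) closes the ring by 5-exo-tet SN2 displacement with inversion at C2 to give (2S,3S,4S,5S)-2-[3-methoxy-4-(tosyloxy)phenyl]-5-ArT-3-(TBS-oxymethyl)-4-(TBDPS-oxymethyl)oxolane F14.
- Bu4NF/AcOH (THF) removes the three silyl groups to give the mono-tosylate of the target, (2S,3S,4S,5S)-2-[3-methoxy-4-(tosyloxy)phenyl]-5-(4-hydroxy-3-methoxyphenyl)-3,4-bis(hydroxymethyl)oxolane F15.
- Mg in MeOH (rt) cleaves the aryl tosylate to give 25.

## Further compounds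

F1 | step 3 | ethyl 3-hydroxy-3-[3-methoxy-4-(triisopropylsilyloxy)phenyl]propanoate (racemic) | CCOC(=O)CC(O)c1ccc(O[Si](C(C)C)(C(C)C)C(C)C)c(OC)c1
F2 | step 3 | ethyl 3-[3-methoxy-4-(triisopropylsilyloxy)phenyl]-3-oxopropanoate | CCOC(=O)CC(=O)c1ccc(O[Si](C(C)C)(C(C)C)C(C)C)c(OC)c1
F3 | step 3 | ethyl (3S)-3-hydroxy-3-[3-methoxy-4-(triisopropylsilyloxy)phenyl]propanoate | CCOC(=O)C[C@H](O)c1ccc(O[Si](C(C)C)(C(C)C)C(C)C)c(OC)c1
F4 | step 3 | ethyl (2R)-2-[(S)-hydroxy(ArT)methyl]pent-4-enoate | C=CC[C@H]([C@H](O)c1ccc(O[Si](C(C)C)(C(C)C)C(C)C)c(OC)c1)C(=O)OCC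
F5 | step 8 | (3S,4S,5S)-4-(TBDPS-oxymethyl)-5-ArT-2-oxooxolane-3-carboxylic acid | O=C1[C@H](C(=O)O)[C@@H](CO[Si](c2ccccc2)(c2ccccc2)C(C)(C)C)[C@@H](c2ccc(O[Si](C(C)C)(C(C)C)C(C)C)c(OC)c2)O1
F6 | step 13 | (2S,3S,4S)-2-(TBS-oxymethyl)-3-(TBDPS-oxymethyl)-4-hydroxy-N-methoxy-N-methyl-4-ArT-butanamide | CON(C)C(=O)[C@H](CO[Si](C)(C)C(C)(C)C)[C@@H](CO[Si](c1ccccc1)(c1ccccc1)C(C)(C)C)[C@H](O)c1ccc(O[Si](C(C)C)(C(C)C)C(C)C)c(OC)c1
F7 | step 13 | (2S,3S,4S)-2-(TBS-oxymethyl)-3-(TBDPS-oxymethyl)-N-methoxy-N-methyl-4-(triethylsilyloxy)-4-ArT-butanamide | CON(C)C(=O)[C@H](CO[Si](C)(C)C(C)(C)C)[C@@H](CO[Si](c1ccccc1)(c1ccccc1)C(C)(C)C)[C@H](O[Si](CC)(CC)CC)c1ccc(O[Si](C(C)C)(C(C)C)C(C)C)c(OC)c1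
F8 | step 13 | 4-bromo-2-methoxyphenyl 4-methylbenzenesulfonate | COc1cc(Br)ccc1OS(=O)(=O)c1ccc(C)cc1
F9 | step 13 | [3-methoxy-4-(4-methylbenzenesulfonyloxy)phenyl]magnesium chloride (LiCl complex) | COc1cc([Mg]Cl)ccc1OS(=O)(=O)c1ccc(C)cc1
F10 | step 13 | (2S,3S,4S)-1-[3-methoxy-4-(tosyloxy)phenyl]-2-(TBS-oxymethyl)-3-(TBDPS-oxymethyl)-4-(triethylsilyloxy)-4-ArT-butan-1-one | COc1cc(C(=O)[C@H](CO[Si](C)(C)C(C)(C)C)[C@@H](CO[Si](c2ccccc2)(c2ccccc2)C(C)(C)C)[C@H](O[Si](CC)(CC)CC)c2ccc(O[Si](C(C)C)(C(C)C)C(C)C)c(OC)c2)ccc1OS(=O)(=O)c1ccc(C)cc1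
F11 | step 13 | (1R,2S,3S,4S)-1-[3-methoxy-4-(tosyloxy)phenyl]-2-(TBS-oxymethyl)-3-(TBDPS-oxymethyl)-4-(triethylsilyloxy)-4-ArT-butan-1-ol | COc1cc([C@H](O)[C@H](CO[Si](C)(C)C(C)(C)C)[C@@H](CO[Si](c2ccccc2)(c2ccccc2)C(C)(C)C)[C@H](O[Si](CC)(CC)CC)c2ccc(O[Si](C(C)C)(C(C)C)C(C)C)c(OC)c2)ccc1OS(=O)(=O)c1ccc(C)cc1
F12 | step 13 | (1R,2S,3S,4S)-1-[3-methoxy-4-(tosyloxy)phenyl]-2-(TBS-oxymethyl)-3-(TBDPS-oxymethyl)-4-(triethylsilyloxy)-4-ArT-butyl methanesulfonate | COc1cc([C@H](OS(C)(=O)=O)[C@H](CO[Si](C)(C)C(C)(C)C)[C@@H](CO[Si](c2ccccc2)(c2ccccc2)C(C)(C)C)[C@H](O[Si](CC)(CC)CC)c2ccc(O[Si](C(C)C)(C(C)C)C(C)C)c(OC)c2)ccc1OS(=O)(=O)c1ccc(C)cc1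
F13 | step 13 | (1R,2S,3S,4S)-4-hydroxy-1-[3-methoxy-4-(tosyloxy)phenyl]-2-(TBS-oxymethyl)-3-(TBDPS-oxymethyl)-4-ArT-butyl methanesulfonate | COc1cc([C@H](OS(C)(=O)=O)[C@H](CO[Si](C)(C)C(C)(C)C)[C@@H](CO[Si](c2ccccc2)(c2ccccc2)C(C)(C)C)[C@H](O)c2ccc(O[Si](C(C)C)(C(C)C)C(C)C)c(OC)c2)ccc1OS(=O)(=O)c1ccc(C)cc1
F14 | step 13 | (2S,3S,4S,5S)-2-[3-methoxy-4-(tosyloxy)phenyl]-5-ArT-3-(TBS-oxymethyl)-4-(TBDPS-oxymethyl)oxolane | COc1cc([C@H]2O[C@H](c3ccc(O[Si](C(C)C)(C(C)C)C(C)C)c(OC)c3)[C@H](CO[Si](c3ccccc3)(c3ccccc3)C(C)(C)C)[C@H]2CO[Si](C)(C)C(C)(C)C)ccc1OS(=O)(=O)c1ccc(C)cc1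
F15 | step 13 | (2S,3S,4S,5S)-2-[3-methoxy-4-(tosyloxy)phenyl]-5-(4-hydroxy-3-methoxyphenyl)-3,4-bis(hydroxymethyl)oxolane | COc1cc([C@H]2O[C@H](c3ccc(O)c(OC)c3)[C@H](CO)[C@H]2CO)ccc1OS(=O)(=O)c1ccc(C)cc1
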